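**Retrosynthetic overview**
- Target 20 is a 2,5-dimethoxy-1,4-benzoquinone (central ring) with an indol-3-yl group at C3 and a 2-(1,1-dimethylallyl)indol-3-yl group at C6. The quinone is unmasked last from the bis-MOM hydroquinone ether 18 (acid, then Ag2O).
- Feature used: in the prenylated indole, C2 carries the quaternary C(CH3)2CH=CH2 carbon and C3 carries the central ring. These are the two alkyne carbons of the 2-alkynyl-trifluoroacetanilide 9, so N1–C2 and C3–C(central ring) are cut together to give 9 and aryl iodide 16.
- 16 comes from a single Suzuki coupling of the symmetrical diiodide 14 with indolylboronate 15. 14 comes from quinone 10 by reduction, MOM protection and double ortho-lithiation/iodination.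
- 9 comes from acid 1 (reduction, oxidation, dibromoolefination) and 2-iodoaniline 5 by a one-pot acetylide/zinc/Negishi coupling, then N-trifluoroacetylation.
- Ring order: all benzene rings, the unsubstituted indole and the central ring are bought. The only ring made is the pyrrole ring of the prenylated indole (step 10).

Key step: step 10

Assumption: the target has no stereocentre and rotation about its aryl–indolyl bonds is taken as free, so only constitution has to be secured; aldehyde 3 is volatile and is carried forward in solution.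

**Step 1**
Reactants: 1 2,2-dimethylbut-3-enoic acid
Product: 2 2,2-dimethylbut-3-en-1-ol
Conditions: LiAlH4, Et2O, 0 °C to rt; aq. NaOH work-up
Reagents that add atoms: none
Why: Hydride reduction of a carboxylic acid with LiAlH4 should give the primary alcohol and leave the isolated, unactivated vinyl group untouched.

**Step 2**
Reactants: 2 2,2-dimethylbut-3-en-1-ol
Product: 3 2,2-dimethylbut-3-enal
Conditions: Dess–Martin periodinane, CH2Cl2, 0 °C to rt; filtered through silica, kept as a CH2Cl2 solution
Reagents that add atoms: none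
Why: Dess–Martin oxidation stops at the aldehyde, which has no α-hydrogen and so can neither enolise nor move its double bond into conjugation.

**Step 3**
Reactants: 3 2,2-dimethylbut-3-enal
Product: 4 1,1-dibromo-3,3-dimethylpenta-1,4-diene
Conditions: CBr4, PPh3, CH2Cl2, 0 °C
Reagents that add atoms: carbon tetrabromide, BrC(Br)(Br)Br
Why: First stage of the Corey–Fuchs homologation, in which the ylide Ph3P=CBr2 formed from CBr4 and PPh3 olefinates the non-enolisable aldehyde in a Wittig reaction.

**Step 4**
Reactants: 4 1,1-dibromo-3,3-dimethylpenta-1,4-diene; 5 2-iodoaniline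
Product: 8 2-(3,3-dimethylpent-4-en-1-ynyl)aniline, via lithium acetylide 6 (not isolated), via alkynylzinc chloride 7 (not isolated)
Conditions: n-BuLi (2.1 equiv), THF, −78 to 0 °C; ZnCl2, 0 °C; then 5, Pd(PPh3)4 (cat.), rt to 45 °C
Reagents that add atoms: none
Why: The second Corey–Fuchs stage (bromine–lithium exchange, Fritsch–Buttenberg–Wiechell shift, deprotonation) gives acetylide 6, which after transmetalation to zinc undergoes Negishi alkynylation of the aryl iodide; alkynylzinc halides tolerate the free NH2 group, and the volatile enyne is never isolated.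

**Step 5**
Reactants: 8 2-(3,3-dimethylpent-4-en-1-ynyl)aniline
Product: 9 N-[2-(3,3-dimethylpent-4-en-1-ynyl)phenyl]-2,2,2-trifluoroacetamide
Conditions: (CF3CO)2O, pyridine, CH2Cl2, 0 °C
Reagents that add atoms: trifluoroacetic anhydride, O=C(OC(=O)C(F)(F)F)C(F)(F)F
Why: N-Acylation of the aniline with the anhydride under mild base installs the acidic trifluoroacetamide that the key step needs, without touching alkyne or alkene.

**Step 6**
Reactants: 10 2,5-dimethoxy-1,4-benzoquinone
Product: 11 2,5-dimethoxybenzene-1,4-diol
Conditions: Na2S2O4, EtOAc/H2O, rt, argon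
Reagents that add atoms: none
Why: Dithionite reduction of a p-quinone to its hydroquinone is a standard two-electron reduction; the electron-rich diol is kept under argon and used at once.

**Step 7**
Reactants: 11 2,5-dimethoxybenzene-1,4-diol
Product: 12 1,4-dimethoxy-2,5-bis(methoxymethoxy)benzene
Conditions: NaH, MOMCl, DMF, 0 °C to rt, argon
Reagents that add atoms: chloromethyl methyl ether (MOMCl), COCCl
Why: Williamson-type O-alkylation of both phenoxides gives acetal ethers that direct the later lithiation, withstand base and palladium, and come off under mild acid.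

**Step 8**
Reactants: 12 1,4-dimethoxy-2,5-bis(methoxymethoxy)benzene
Product: 14 1,4-diiodo-2,5-dimethoxy-3,6-bis(methoxymethoxy)benzene, via dilithioarene 13 (not isolated)
Conditions: n-BuLi (3 equiv), TMEDA, Et2O, 0 °C to rt; I2 in THF, −78 °C to rt
Reagents that add atoms: iodine, II
Why: Double directed ortho-metalation should succeed because each remaining ring C–H lies between a methoxy and a methoxymethoxy group, the most activated position for lithiation, and iodinolysis of 13 then gives the diiodide.

**Step 9**
Reactants: 14 1,4-diiodo-2,5-dimethoxy-3,6-bis(methoxymethoxy)benzene (threefold excess); 15 tert-butyl 3-(4,4,5,5-tetramethyl-1,3,2-dioxaborolan-2-yl)indole-1-carboxylate (1-Boc-indole-3-boronic acid pinacol ester)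
Product: 16 tert-butyl 3-[4-iodo-2,5-dimethoxy-3,6-bis(methoxymethoxy)phenyl]indole-1-carboxylate
Conditions: PdCl2(dppf) (cat.), K3PO4, 1,4-dioxane/H2O, 80 °C; unreacted 14 recovered
Reagents that add atoms: none
Why: Suzuki–Miyaura coupling in which the excess of symmetrical diiodide biases the statistics towards monoarylation, while the Boc group slows protodeboronation of the 3-indolylboronate and masks the indole NH.

**Step 10**
Reactants: 9 N-[2-(3,3-dimethylpent-4-en-1-ynyl)phenyl]-2,2,2-trifluoroacetamide; 16 tert-butyl 3-[4-iodo-2,5-dimethoxy-3,6-bis(methoxymethoxy)phenyl]indole-1-carboxylate (1.5 equiv)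
Product: 18 tert-butyl 3-{2,5-dimethoxy-3,6-bis(methoxymethoxy)-4-[2-(2-methylbut-3-en-2-yl)-1H-indol-3-yl]phenyl}indole-1-carboxylate, via N-trifluoroacetylindole 17 (not isolated)
Conditions: Pd(PPh3)4 (10 mol %), K2CO3 (3 equiv), MeCN, 80 °C; aq. NaHCO3 work-up
Reagents that add atoms: none
Why: Oxidative addition of 16 to zerovalent palladium gives a divalent arylpalladium iodide, which complexes the triple bond of 9 and makes it electrophilic. The carbonate-deprotonated amide nitrogen then adds to the alkyne carbon bearing the quaternary carbon, on the face opposite to palladium, closing the pyrrole ring in a 5-endo-dig mode (N1–C2); reductive elimination from the resulting 3-indolyl(aryl)palladium forms the C3–aryl bond and regenerates the catalyst, and the N-trifluoroacetyl group of 17 is then lost to carbonate and water. The closest known reaction type is the palladium-catalysed cyclisation–arylation of 2-alkynyltrifluoroacetanilides with aryl iodides (Cacchi indole synthesis), here extended to a di-ortho-alkoxy aryl iodide and a tert-alkyl alkyne. No stereocentre is formed. The step needs arylative cyclisation to outrun plain cyclisation to the 3-unsubstituted indole and Heck arylation of the vinyl group: the weakly nucleophilic, acidic trifluoroacetamide closes only onto a palladium-bound alkyne, the vinyl group sits on a quaternary carbon and is the poorer ligand, and 16 is used in excess. Since the pyrrole ring and the C3–aryl bond arise on one palladium centre, no preformed, congested 2-tert-alkylindole has to attack the core.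

**Step 11**
Reactants: 18 tert-butyl 3-{2,5-dimethoxy-3,6-bis(methoxymethoxy)-4-[2-(2-methylbut-3-en-2-yl)-1H-indol-3-yl]phenyl}indole-1-carboxylate
Product: 19 2-(1H-indol-3-yl)-3,6-dimethoxy-5-[2-(2-methylbut-3-en-2-yl)-1H-indol-3-yl]benzene-1,4-diol
Conditions: HCl (ca. 1.25 M) in anhydrous MeOH/THF, 45 °C, argon
Reagents that add atoms: none
Why: Acid-catalysed acetal exchange passes both methoxymethyl groups to methanol as dimethoxymethane and HCl cleaves the indole carbamate with loss of isobutene and CO2, while the monosubstituted vinyl group on a quaternary carbon should resist protonation at this acidity and anhydrous methanol leaves the aryl methyl ethers intact.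

**Step 12**
Reactants: 19 2-(1H-indol-3-yl)-3,6-dimethoxy-5-[2-(2-methylbut-3-en-2-yl)-1H-indol-3-yl]benzene-1,4-diol
Product: 20 2-(1H-indol-3-yl)-3,6-dimethoxy-5-[2-(2-methylbut-3-en-2-yl)-1H-indol-3-yl]cyclohexa-2,5-diene-1,4-dione (target)
Conditions: Ag2O, Na2SO4, Et2O/CH2Cl2, rt
Reagents that add atoms: none
Why: Ag2O oxidises the electron-rich hydroquinone to the p-quinone under neutral, non-nucleophilic conditions, so the two vinylogous methyl esters, both indole NH groups and the vinyl group should stay untouched.

**Compound list**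
1 | 2,2-dimethylbut-3-enoic acid | C=CC(C)(C)C(=O)O | starting material
2 | 2,2-dimethylbut-3-en-1-ol | C=CC(C)(C)CO | intermediate
3 | 2,2-dimethylbut-3-enal | C=CC(C)(C)C=O | intermediate
4 | 1,1-dibromo-3,3-dimethylpenta-1,4-diene | C=CC(C)(C)C=C(Br)Br | intermediate
5 | 2-iodoaniline | Nc1ccccc1I | starting material
6 | lithium 3,3-dimethylpent-4-en-1-yn-1-ide | C=CC(C)(C)C#C[Li] | intermediate (not isolated)
7 | chloro(3,3-dimethylpent-4-en-1-ynyl)zinc | C=CC(C)(C)C#C[Zn]Cl | intermediate (not isolated)
8 | 2-(3,3-dimethylpent-4-en-1-ynyl)aniline | C=CC(C)(C)C#Cc1ccccc1N | intermediate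
9 | N-[2-(3,3-dimethylpent-4-en-1-ynyl)phenyl]-2,2,2-trifluoroacetamide | C=CC(C)(C)C#Cc1ccccc1NC(=O)C(F)(F)F | intermediate
10 | 2,5-dimethoxy-1,4-benzoquinone | COC1=CC(=O)C(OC)=CC1=O | starting material
11 | 2,5-dimethoxybenzene-1,4-diol | COc1cc(O)c(OC)cc1O | intermediate
12 | 1,4-dimethoxy-2,5-bis(methoxymethoxy)benzene | COCOc1cc(OC)c(OCOC)cc1OC | intermediate
13 | [2,5-dimethoxy-3,6-bis(methoxymethoxy)-1,4-phenylene]dilithium | COCOc1c([Li])c(OC)c(OCOC)c([Li])c1OC | intermediate (not isolated)
14 | 1,4-diiodo-2,5-dimethoxy-3,6-bis(methoxymethoxy)benzene | COCOc1c(I)c(OC)c(OCOC)c(I)c1OC | intermediate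
15 | tert-butyl 3-(4,4,5,5-tetramethyl-1,3,2-dioxaborolan-2-yl)indole-1-carboxylate | CC(C)(C)OC(=O)n1cc(B2OC(C)(C)C(C)(C)O2)c2ccccc21 | starting material
16 | tert-butyl 3-[4-iodo-2,5-dimethoxy-3,6-bis(methoxymethoxy)phenyl]indole-1-carboxylate | COCOc1c(I)c(OC)c(OCOC)c(-c2cn(C(=O)OC(C)(C)C)c3ccccc23)c1OC | intermediate
17 | tert-butyl 3-{2,5-dimethoxy-3,6-bis(methoxymethoxy)-4-[2-(2-methylbut-3-en-2-yl)-1-(trifluoroacetyl)indol-3-yl]phenyl}indole-1-carboxylate | C=CC(C)(C)c1n(C(=O)C(F)(F)F)c2ccccc2c1-c1c(OC)c(OCOC)c(-c2cn(C(=O)OC(C)(C)C)c3ccccc23)c(OC)c1OCOC | intermediate (not isolated)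
18 | tert-butyl 3-{2,5-dimethoxy-3,6-bis(methoxymethoxy)-4-[2-(2-methylbut-3-en-2-yl)-1H-indol-3-yl]phenyl}indole-1-carboxylate | C=CC(C)(C)c1[nH]c2ccccc2c1-c1c(OC)c(OCOC)c(-c2cn(C(=O)OC(C)(C)C)c3ccccc23)c(OC)c1OCOC | intermediate
19 | 2-(1H-indol-3-yl)-3,6-dimethoxy-5-[2-(2-methylbut-3-en-2-yl)-1H-indol-3-yl]benzene-1,4-diol | C=CC(C)(C)c1[nH]c2ccccc2c1-c1c(OC)c(O)c(-c2c[nH]c3ccccc23)c(OC)c1O | intermediate
20 | 2-(1H-indol-3-yl)-3,6-dimethoxy-5-[2-(2-methylbut-3-en-2-yl)-1H-indol-3-yl]cyclohexa-2,5-diene-1,4-dione | C=CC(C)(C)c1[nH]c2ccccc2c1C1=C(OC)C(=O)C(c2c[nH]c3ccccc23)=C(OC)C1=O | target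

**Step count**
Total: 12 steps. Longest linear sequence: 8 steps (steps 1–5, 10, 11, 12).

**Steps most likely to fail**

Step 10. The crowded arylpalladium may engage the alkyne too slowly, so that proton-terminated cyclisation to the 3-unsubstituted indole, reductive loss of iodine from 16, or Heck arylation at the vinyl group consumes the partners. Partial loss of Boc under the carbonate conditions would be harmless, since step 11 removes it anyway. The fallback sets out from 16 (with 4 and 5) and comes back at 18. Zinc acetylide 7 is generated from 4 as in step 4 and coupled with 16 under Pd(PPh3)4 (Negishi alkynylation) to give the internal alkyne tert-butyl 3-[4-(3,3-dimethylpent-4-en-1-ynyl)-2,5-dimethoxy-3,6-bis(methoxymethoxy)phenyl]indole-1-carboxylate F1. Larock heteroannulation of F1 with 2-iodoaniline 5 (Pd(OAc)2, LiCl, K2CO3, DMF, 100 °C) then closes the same pyrrole ring by syn-carbopalladation and C–N reductive elimination. The tert-alkyl terminus is expected to end up next to nitrogen as the bulkier alkyne substituent, which gives 18. In this variant the nitrogen cannot bond to the alkyne before the carbon–carbon bond at C3 exists, so the 3-unsubstituted indole cannot form.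

Step 9. Over-arylation to the bis-indolyl arene may compete, or 15 may protodeboronate before it transmetalates at the di-ortho-alkoxy iodide. The fallback sets out from 14 and comes back at 16. One C–I bond of 14 is exchanged with i-PrMgCl·LiCl (1.0 equiv, THF, −20 °C; a second exchange on the electron-rich aryl Grignard should be much slower) to give [4-iodo-2,5-dimethoxy-3,6-bis(methoxymethoxy)phenyl]magnesium chloride F2. ZnCl2 converts this into [4-iodo-2,5-dimethoxy-3,6-bis(methoxymethoxy)phenyl]zinc chloride F3. Negishi coupling of F3 with tert-butyl 3-iodoindole-1-carboxylate F4 (bought, or made from 3-iodoindole and Boc2O; Pd2(dba)3/tri(2-furyl)phosphine, THF, 25–40 °C) gives 16. The unhindered iodoindole should undergo oxidative addition much faster than the di-ortho-substituted C–I bond that remains on the zinc reagent and on the product.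

Step 11. Under protic acid the tert-butyl cation or formaldehyde equivalents may alkylate the electron-rich indole and hydroquinone rings, the vinyl group may be protonated and captured by the neighbouring phenol, or the carbamate may cleave too slowly. The fallback sets out from 18 and comes back at 19. K2CO3 in MeOH/THF at 50 °C removes the indole carbamate by methanolysis to give 3-[4-(1H-indol-3-yl)-2,5-dimethoxy-3,6-bis(methoxymethoxy)phenyl]-2-(2-methylbut-3-en-2-yl)-1H-indole F5. TMSOTf/2,2'-bipyridyl in MeCN at 0 °C then converts both aryl MOM ethers, under buffered non-protic conditions, into the bis(trimethylsilyl) ether 3-[4-(1H-indol-3-yl)-2,5-dimethoxy-3,6-bis(trimethylsilyloxy)phenyl]-2-(2-methylbut-3-en-2-yl)-1H-indole F6. Addition of water hydrolyses F6 to 19, which is oxidised as in step 12.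

**Further compounds**
F1 | step 10 | tert-butyl 3-[4-(3,3-dimethylpent-4-en-1-ynyl)-2,5-dimethoxy-3,6-bis(methoxymethoxy)phenyl]indole-1-carboxylate | C=CC(C)(C)C#Cc1c(OC)c(OCOC)c(-c2cn(C(=O)OC(C)(C)C)c3ccccc23)c(OC)c1OCOC
F2 | step 9 | [4-iodo-2,5-dimethoxy-3,6-bis(methoxymethoxy)phenyl]magnesium chloride | COCOc1c(I)c(OC)c(OCOC)c([Mg]Cl)c1OC
F3 | step 9 | [4-iodo-2,5-dimethoxy-3,6-bis(methoxymethoxy)phenyl]zinc chloride | COCOc1c(I)c(OC)c(OCOC)c([Zn]Cl)c1OC
F4 | step 9 | tert-butyl 3-iodoindole-1-carboxylate | CC(C)(C)OC(=O)n1cc(I)c2ccccc21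
F5 | step 11 | 3-[4-(1H-indol-3-yl)-2,5-dimethoxy-3,6-bis(methoxymethoxy)phenyl]-2-(2-methylbut-3-en-2-yl)-1H-indole | C=CC(C)(C)c1[nH]c2ccccc2c1-c1c(OC)c(OCOC)c(-c2c[nH]c3ccccc23)c(OC)c1OCOC
F6 | step 11 | 3-[4-(1H-indol-3-yl)-2,5-dimethoxy-3,6-bis(trimethylsilyloxy)phenyl]-2-(2-methylbut-3-en-2-yl)-1H-indole | C=CC(C)(C)c1[nH]c2ccccc2c1-c1c(OC)c(O[Si](C)(C)C)c(-c2c[nH]c3ccccc23)c(OC)c1O[Si](C)(C)C
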